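**Retrosynthetic overview**
1. Key bond: the lactone aryl O–C(=O) bond of 12, closed last. Opening it and masking both ring phenols as OMe gives the open (R)-3,3-diarylpropanoate 10.
2. 10 ⇒ racemic 8. The C–H stereocentre is erased by oxidation to p-quinone methide 9 and rewritten by a catalytic asymmetric 1,6-hydride transfer (new step).
3. 8 ⇒ aryl-pyranone 6 + methyl p-coumarate 7 by acid hydroarylation. The two OMe groups steer attack to the carbon between OMe and CH3.
4. 6 ⇒ acid 1 + methoxycrotonate 2: γ-acylation, then the pyranone is closed by enol lactonisation (C–O).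
5. Ring order: pyranone first (step 1), dihydrocoumarin last (step 4). Both rings are closed through C–O bonds.

Assumption: 1, 2 and 7 are catalogue chemicals, and the phosphoric acid antipode that gives the (R) product is fixed by one test run.

**Step 1**
Reactants: 1 2,4-dimethoxy-6-methylbenzoic acid; 2 methyl (E)-3-methoxybut-2-enoate
Product: 6 6-(2,4-dimethoxy-6-methylphenyl)-4-methoxy-2H-pyran-2-one, via acid chloride 3 (not isolated), via lithium dienolate 4 (not isolated), via open-chain keto ester 5 (not isolated)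
Conditions: 1, (COCl)2, cat. DMF, CH2Cl2, rt, evaporate; 2 (2.2 equiv), LDA (2.2 equiv), THF, −78 °C, add 3, −78 °C to rt; aq HCl; crude, cat. DBU, PhMe, 80 °C
Reagents that add atoms: none
Why: Vinylogous Claisen acylation, in which dienolate 4 (the anion that is silylated to make Brassard's diene) is acylated at its γ-carbon by 3, and because the E-alkene holds the new aroylmethyl group cis to CO2Me, the enol oxygen of 5 closes the 2-pyranone by lactonisation with loss of MeOH; no stereocentre is formed.

**Step 2**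
Reactants: 6 6-(2,4-dimethoxy-6-methylphenyl)-4-methoxy-2H-pyran-2-one; 7 methyl (E)-3-(4-hydroxyphenyl)prop-2-enoate
Product: 8 racemic methyl 3-[4,6-dimethoxy-2-methyl-3-(4-methoxy-2-oxo-2H-pyran-6-yl)phenyl]-3-(4-hydroxyphenyl)propanoate
Conditions: TFA, 50 °C, slow addition of 7 (1.3 equiv), 16 h
Reagents that add atoms: none
Why: Brønsted-acid hydroarylation (Friedel–Crafts conjugate alkylation of an electron-rich cinnamate), in which TFA protonates 7 at Cα to the p-hydroxybenzyl cation, this attacks the one ring carbon of 6 that is para to one OMe, ortho to the other and not wedged between two OMe groups (the site at which 3,5-dimethoxytoluene derivatives are brominated and formylated), the protonated pyranone is switched off, and the stereocentre is formed racemic on purpose.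

**Step 3**
Reactants: 8 racemic methyl 3-[4,6-dimethoxy-2-methyl-3-(4-methoxy-2-oxo-2H-pyran-6-yl)phenyl]-3-(4-hydroxyphenyl)propanoate
Product: 10 methyl (3R)-3-[4,6-dimethoxy-2-methyl-3-(4-methoxy-2-oxo-2H-pyran-6-yl)phenyl]-3-(4-hydroxyphenyl)propanoate, via p-quinone methide 9 (not isolated)
Conditions: DDQ (1.05 equiv), PhMe, 0 °C, 20 min; filter; TRIP (5 mol %, the antipode that furnishes (R)-10), Hantzsch ester (1.5 equiv), 4 Å MS, PhMe, −20 °C to rt
Reagents that add atoms: none
Why: Proposed new method: one-pot redox deracemisation of a diarylmethine, in which DDQ abstracts the doubly benzylic hydride of 8 (para to the free OH and ortho/para to both OMe groups), loss of the phenol proton gives the planar p-quinone methide 9 whose unsubstituted quinoid ring has no E/Z isomers, so C3 is erased; the chiral phosphoric acid then hydrogen-bonds the quinone-methide carbonyl and the N–H of the Hantzsch ester and steers the 1,6-hydride transfer to one face of the exocyclic carbon, whose two substituents (a perpendicular 2,6-disubstituted aryl against CH2CO2Me) differ strongly in size, giving (R)-10, and any 9 that tautomerises to the β,β-diarylacrylate re-enters by acid re-protonation; the closest known reaction types are the phosphoric-acid/Hantzsch-ester transfer hydrogenation of in situ formed quinone methides to 1,1-diarylalkanes and oxidation-then-asymmetric-reduction deracemisations of benzylic ethers and amines.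

**Step 4**
Reactants: 10 methyl (3R)-3-[4,6-dimethoxy-2-methyl-3-(4-methoxy-2-oxo-2H-pyran-6-yl)phenyl]-3-(4-hydroxyphenyl)propanoate
Product: 12 (4R)-7-hydroxy-4-(4-hydroxyphenyl)-6-(4-methoxy-2-oxo-2H-pyran-6-yl)-5-methyl-3,4-dihydro-2H-chromen-2-one, via seco diphenol ester 11 (not isolated)
Conditions: BBr3 (5 equiv), CH2Cl2, −78 to 0 °C; aq NaHCO3
Reagents that add atoms: none
Why: BBr3 aryl methyl ether cleavage followed by lactonisation (intramolecular transesterification), in which the two aryl OMe groups should be cleaved faster at or below 0 °C than the vinylogous-ester OMe of the pyranone (by analogy with the survival of methyl esters under these conditions), the freed phenol next to the side chain in 11 closes the aryl ester C–O bond spontaneously because the ortho methyl and β-aryl groups press it onto the ester (trimethyl-lock effect), the other phenol has no acyl partner, and C4 is not touched so (R) is kept.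

**Compound list**
1 | 2,4-dimethoxy-6-methylbenzoic acid | COc1cc(C)c(C(=O)O)c(OC)c1 | starting material
2 | methyl (E)-3-methoxybut-2-enoate | CO/C(C)=C/C(=O)OC | starting material
3 | 2,4-dimethoxy-6-methylbenzoyl chloride | COc1cc(C)c(C(=O)Cl)c(OC)c1 | intermediate
4 | lithium 1,3-dimethoxybuta-1,3-dien-1-olate (γ-deprotonated 2) | [Li+].[O-]C(OC)=CC(=C)OC | intermediate
5 | methyl (E)-5-(2,4-dimethoxy-6-methylphenyl)-3-methoxy-5-oxopent-2-enoate | COC(=O)/C=C(/OC)CC(=O)c1c(C)cc(OC)cc1OC | intermediate
6 | 6-(2,4-dimethoxy-6-methylphenyl)-4-methoxy-2H-pyran-2-one | COc1cc(-c2c(C)cc(OC)cc2OC)oc(=O)c1 | intermediate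
7 | methyl (E)-3-(4-hydroxyphenyl)prop-2-enoate (methyl p-coumarate) | COC(=O)/C=C/c1ccc(O)cc1 | starting material
8 | racemic methyl 3-[4,6-dimethoxy-2-methyl-3-(4-methoxy-2-oxo-2H-pyran-6-yl)phenyl]-3-(4-hydroxyphenyl)propanoate | COC(=O)CC(c1ccc(O)cc1)c1c(C)c(-c2cc(OC)cc(=O)o2)c(OC)cc1OC | intermediate
9 | methyl 3-[4,6-dimethoxy-2-methyl-3-(4-methoxy-2-oxo-2H-pyran-6-yl)phenyl]-3-(4-oxocyclohexa-2,5-dien-1-ylidene)propanoate | COC(=O)CC(=C1C=CC(=O)C=C1)c1c(C)c(-c2cc(OC)cc(=O)o2)c(OC)cc1OC | intermediate
10 | methyl (3R)-3-[4,6-dimethoxy-2-methyl-3-(4-methoxy-2-oxo-2H-pyran-6-yl)phenyl]-3-(4-hydroxyphenyl)propanoate | COc1cc(-c2c(OC)cc(OC)c(c2C)[C@@H](c2ccc(O)cc2)CC(=O)OC)oc(=O)c1 | intermediate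
11 | methyl (3R)-3-[4,6-dihydroxy-2-methyl-3-(4-methoxy-2-oxo-2H-pyran-6-yl)phenyl]-3-(4-hydroxyphenyl)propanoate | COc1cc(-c2c(O)cc(O)c(c2C)[C@@H](c2ccc(O)cc2)CC(=O)OC)oc(=O)c1 | intermediate
12 | (4R)-7-hydroxy-4-(4-hydroxyphenyl)-6-(4-methoxy-2-oxo-2H-pyran-6-yl)-5-methyl-3,4-dihydro-2H-chromen-2-one | COc1cc(-c2c(O)cc3c(c2C)[C@@H](c2ccc(O)cc2)CC(=O)O3)oc(=O)c1 | target

**Total steps:** 4. **Longest linear sequence:** 4 (1 → 6 → 8 → 10 → 12).

**Three steps most likely to fail**

Step 3 (the new step). Quinone methide 9 may oligomerise or rest as the acrylate tautomer, and the ee may be low. The fallback is a classical resolution, which is known chemistry, and it sets out from 6. Compound 6 is hydroarylated as in step 2, but with (E)-4-hydroxycinnamic acid, to give racemic 3-[4,6-dimethoxy-2-methyl-3-(4-methoxy-2-oxo-2H-pyran-6-yl)phenyl]-3-(4-hydroxyphenyl)propanoic acid F1. Crystallisation with 1-phenylethylamine (antipode chosen by screening) gives the single diastereomeric salt 1-phenylethylammonium (3R)-3-[4,6-dimethoxy-2-methyl-3-(4-methoxy-2-oxo-2H-pyran-6-yl)phenyl]-3-(4-hydroxyphenyl)propanoate F2. Acidification frees (3R)-3-[4,6-dimethoxy-2-methyl-3-(4-methoxy-2-oxo-2H-pyran-6-yl)phenyl]-3-(4-hydroxyphenyl)propanoic acid F3. BBr3 as in step 4 then gives (3R)-3-[4,6-dihydroxy-2-methyl-3-(4-methoxy-2-oxo-2H-pyran-6-yl)phenyl]-3-(4-hydroxyphenyl)propanoic acid F4, which lactonises in the flask. The fallback comes back to the route at 12.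

Step 2. The site is hindered, the coumarate may oligomerise, and attack may occur at the carbon between the two OMe groups. The fallback fixes the site with a halogen and uses only known couplings, and it sets out from 6. NBS in MeCN at 0 °C is expected to brominate the dimethoxyarene faster than the pyranone, giving 6-(3-bromo-4,6-dimethoxy-2-methylphenyl)-4-methoxy-2H-pyran-2-one F5. A Heck reaction with methyl acrylate (Pd2(dba)3, P(t-Bu)3, Cy2NMe, dioxane, 100 °C) gives methyl (E)-3-[4,6-dimethoxy-2-methyl-3-(4-methoxy-2-oxo-2H-pyran-6-yl)phenyl]prop-2-enoate F6. BBr3 (demethylation, E/Z isomerisation, lactonisation) gives 7-hydroxy-6-(4-methoxy-2-oxo-2H-pyran-6-yl)-5-methyl-2H-chromen-2-one F7. The Hayashi–Miyaura 1,4-addition of 4-hydroxyphenylboronic acid with Rh(acac)(C2H4)2/(R)-Segphos in dioxane/water at 60 °C sets (4R). This fallback comes back to the route at 12 and bypasses steps 3 and 4.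

Step 4. The pyranone OMe may be lost together with the aryl OMe groups. The fallback deprotects fully and then puts the one methyl back, and it sets out from 10. Excess BBr3 at rt strips every methyl group and gives (4R)-7-hydroxy-6-(4-hydroxy-2-oxo-2H-pyran-6-yl)-4-(4-hydroxyphenyl)-5-methyl-3,4-dihydro-2H-chromen-2-one F8. TMSCHN2 (1.0 equiv) in PhMe/MeOH at 0 °C then methylates only the vinylogous-acid OH of the pyranone (pKa about 5, against 9–10 for the phenols). The fallback comes back to the route at 12.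

**Further compounds**
F1 | step 3 | racemic 3-[4,6-dimethoxy-2-methyl-3-(4-methoxy-2-oxo-2H-pyran-6-yl)phenyl]-3-(4-hydroxyphenyl)propanoic acid | OC(=O)CC(c1ccc(O)cc1)c1c(C)c(-c2cc(OC)cc(=O)o2)c(OC)cc1OC
F2 | step 3 | 1-phenylethylammonium (3R)-3-[4,6-dimethoxy-2-methyl-3-(4-methoxy-2-oxo-2H-pyran-6-yl)phenyl]-3-(4-hydroxyphenyl)propanoate (single diastereomer; configuration of the amine not encoded in the SMILES) | COc1cc(-c2c(OC)cc(OC)c(c2C)[C@@H](c2ccc(O)cc2)CC(=O)[O-])oc(=O)c1.CC([NH3+])c1ccccc1
F3 | step 3 | (3R)-3-[4,6-dimethoxy-2-methyl-3-(4-methoxy-2-oxo-2H-pyran-6-yl)phenyl]-3-(4-hydroxyphenyl)propanoic acid | COc1cc(-c2c(OC)cc(OC)c(c2C)[C@@H](c2ccc(O)cc2)CC(=O)O)oc(=O)c1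
F4 | step 3 | (3R)-3-[4,6-dihydroxy-2-methyl-3-(4-methoxy-2-oxo-2H-pyran-6-yl)phenyl]-3-(4-hydroxyphenyl)propanoic acid | COc1cc(-c2c(O)cc(O)c(c2C)[C@@H](c2ccc(O)cc2)CC(=O)O)oc(=O)c1
F5 | step 2 | 6-(3-bromo-4,6-dimethoxy-2-methylphenyl)-4-methoxy-2H-pyran-2-one | COc1cc(-c2c(C)c(Br)c(OC)cc2OC)oc(=O)c1
F6 | step 2 | methyl (E)-3-[4,6-dimethoxy-2-methyl-3-(4-methoxy-2-oxo-2H-pyran-6-yl)phenyl]prop-2-enoate | COC(=O)/C=C/c1c(C)c(-c2cc(OC)cc(=O)o2)c(OC)cc1OC
F7 | step 2 | 7-hydroxy-6-(4-methoxy-2-oxo-2H-pyran-6-yl)-5-methyl-2H-chromen-2-one | COc1cc(-c2c(O)cc3oc(=O)ccc3c2C)oc(=O)c1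
F8 | step 4 | (4R)-7-hydroxy-6-(4-hydroxy-2-oxo-2H-pyran-6-yl)-4-(4-hydroxyphenyl)-5-methyl-3,4-dihydro-2H-chromen-2-one | Oc1cc(-c2c(O)cc3c(c2C)[C@@H](c2ccc(O)cc2)CC(=O)O3)oc(=O)c1
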